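A direct plan would make ring A and ring B separately and join them at the ester late: the ring A catechol 1-[4-(benzyloxy)-2,3-dihydroxy-6-pentylphenyl]ethan-1-one A1 and the ring B iodide 5-(benzyloxy)-2-iodo-1-methoxy-3-propylbenzene A2 would be joined under CO with Pd(OAc)2 and a diphosphine, and hydrogenolysis would follow. Its weakest steps would be:
- The carbonylative ester formation from A1 and A2: it would need oxidative addition at an electron-rich aryl iodide with two ortho substituents and C–O bond formation with a catechol that can chelate the metal and offers two oxygens, and it would stake both branches on one late step.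
- The run-up to A2: mono-demethylation of a dimethyl ether, silylation to triisopropyl(3-methoxy-5-propylphenoxy)silane A3, iodination and exchange of the silyl for a benzyl group would be four operations that add a single iodine atom to a simple ring.
- The iodination of A3: two ring carbons are activated alike (para to the silyloxy or para to the methoxy group), and only the bulk of the silyl group would decide between them.

**Retrosynthetic overview**
Ring B bears OMe at C2 beside the carboxyl-bearing C1, a free OH at C4 and propyl at C6. This is the pattern that the diene (MeO)2C=CH–C(OSiMe3)=CH2 leaves on an alk-2-ynoate, so ring B is cut at C1–C2 and C5–C6 and built last by a Diels–Alder benzannulation.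
The precursor is the hex-2-ynoate of ring A: the ester C–O bond is made early, between an unhindered alkynoic acid and the only non-chelated hydroxyl (O-3) of the 4-O-benzyl ring A catechol.
Ring A is bought as an arene (5-bromo-1,2,3-trimethoxybenzene) and dressed by Kumada coupling, Friedel–Crafts acetylation, demethylation and one benzylation; the diene comes in two steps from 1,1-dimethoxyethene.
By design no 2,6-disubstituted benzoyl unit is esterified, no aryl iodide or carbonylation is needed, and ring B is made with its methyl ether and free hydroxyl in place, without a protecting-group step of its own.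

Key step: step 8

Remark: the target has no stereocentre and no double-bond geometry; the ester oxygen is the central oxygen (O-3) of the 2,3,4-trioxygenated acetophenone ring A, as the SMILES shows.

**Step 1**
Reactants: 1 5-bromo-1,2,3-trimethoxybenzene; 2 pentylmagnesium bromide
Product: 3 1,2,3-trimethoxy-5-pentylbenzene
Conditions: NiCl2(Ph2P(CH2)3PPh2) (2 mol %), THF, 0 → 50 °C
Reagents that add atoms: none
Why: Kumada–Corriu cross-coupling of an aryl bromide with a primary alkyl Grignard reagent, in which the chelating diphosphine on nickel should suppress β-hydride elimination and the methyl ethers are inert.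

**Step 2**
Reactants: 3 1,2,3-trimethoxy-5-pentylbenzene; 4 acetyl chloride
Product: 5 1-(2,3,4-trimethoxy-6-pentylphenyl)ethan-1-one
Conditions: AlCl3 (1.2 equiv), CH2Cl2, 0 °C
Reagents that add atoms: none
Why: Friedel–Crafts acylation in which the two free ring carbons are equivalent by symmetry (each ortho to one methoxy group and para to another), so one regioisomer should form, and any methyl ether next to the ketone that AlCl3 cleaves converges in step 3.

**Step 3**
Reactants: 5 1-(2,3,4-trimethoxy-6-pentylphenyl)ethan-1-one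
Product: 6 1-(2,3,4-trihydroxy-6-pentylphenyl)ethan-1-one
Conditions: BBr3 (5 equiv), CH2Cl2, −78 °C → rt; then H2O; under N2
Reagents that add atoms: none
Why: Lewis-acid ether cleavage (BBr3 demethylation) of all three aryl methyl ethers, which the aryl ketone and the alkyl chain should tolerate.

**Step 4**
Reactants: 6 1-(2,3,4-trihydroxy-6-pentylphenyl)ethan-1-one
Product: 7 1-[4-(benzyloxy)-2,3-dihydroxy-6-pentylphenyl]ethan-1-one
Conditions: BnBr (1.05 equiv), NaHCO3 (1.5 equiv), MeCN, 70 °C, N2
Reagents that add atoms: benzyl bromide, BrCc1ccccc1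
Why: Williamson etherification under weak-base control, in which NaHCO3 should ionise only the most acidic hydroxyl (para to the acetyl group), while O-2 is tied to the ketone by a hydrogen bond and O-3 is the least acidic.

**Step 5**
Reactants: 7 1-[4-(benzyloxy)-2,3-dihydroxy-6-pentylphenyl]ethan-1-one; 8 hex-2-ynoic acid
Product: 9 3-acetyl-6-(benzyloxy)-2-hydroxy-4-pentylphenyl hex-2-ynoate
Conditions: N,N'-dicyclohexylcarbodiimide (1.1 equiv), 4-(dimethylamino)pyridine (5 mol %), CH2Cl2, 0 °C → rt
Reagents that add atoms: none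
Why: Steglich esterification of an unhindered acid (carboxyl on an sp carbon) at the only hydroxyl not held in the hydrogen bond to the ketone, O-3, which is also the thermodynamic site because an acyl shift to O-2 would cost that hydrogen bond.

**Step 6**
Reactants: 10 1,1-dimethoxyethene; 4 acetyl chloride
Product: 11 4,4-dimethoxybut-3-en-2-one
Conditions: pyridine (1.2 equiv), Et2O, −20 °C → rt
Reagents that add atoms: none
Why: C-acylation of a ketene acetal at its nucleophilic CH2 carbon by the N-acetylpyridinium salt, followed by loss of a proton from the dimethoxycarbenium ion, should give the push–pull enone.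

**Step 7**
Reactants: 11 4,4-dimethoxybut-3-en-2-one
Product: 13 1,1-dimethoxy-3-(trimethylsilyloxy)buta-1,3-diene, via lithium dienolate of the enone 12 (not isolated)
Conditions: LiN(iPr)2 (1.1 equiv), THF, −78 °C; then Me3SiCl, −78 °C → rt
Reagents that add atoms: chlorotrimethylsilane, C[Si](C)(C)Cl
Why: Kinetic enolisation of the methyl ketone (the only acidic C–H, as the β-carbon bears two methoxy groups and no hydrogen) and O-silylation of the enolate (silyl enol ether formation) should give the diene, which is distilled and used at once.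

**Step 8**
Reactants: 9 3-acetyl-6-(benzyloxy)-2-hydroxy-4-pentylphenyl hex-2-ynoate; 13 1,1-dimethoxy-3-(trimethylsilyloxy)buta-1,3-diene
Product: 17 3-acetyl-6-(benzyloxy)-2-hydroxy-4-pentylphenyl 4-hydroxy-2-methoxy-6-propylbenzoate, via silyl ether of the alkynoate 14 (not isolated), via cyclohexa-1,4-diene cycloadduct 15 (not isolated), via bis(trimethylsilyl) ether of the depside 16 (not isolated)
Conditions: N,O-bis(trimethylsilyl)acetamide (1.2 equiv), toluene, rt; then 13 (2.5 equiv), 110 °C, sealed tube; then 1 M HCl, THF, 0 °C → rt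
Reagents that add atoms: none
Why: After the chelated phenol of 9 has been capped in the flask as its trimethylsilyl ether 14, so that no acidic proton meets the ketene acetal, the electron-rich diene and the electron-poor alkynoate should undergo a normal-demand [4+2] cycloaddition (Diels–Alder reaction), concerted but asynchronous, in which the unsubstituted terminus C4 of the diene bonds to the β-carbon of the alkynoate and the ketene acetal carbon C1 bonds to the α-carbon. The closest known reaction type is the Diels–Alder benzannulation of 1,1-dialkoxy-3-silyloxybuta-1,3-dienes with alkyl alk-2-ynoates to 6-alkyl-4-hydroxy-2-methoxybenzoates, and an aryl ester is a stronger acceptor than an alkyl ester. Ring B closes by this intermolecular cycloaddition, which forms its bonds C1–C2 and C5–C6 in one operation, and the cyclohexa-1,4-diene 15 then loses methanol from its ketal carbon and becomes aromatic, so that one methoxy group stays at C2 and the silyloxy group at C4. No stereocentre is formed. The step needs regioselectivity, secured by the matching polarisation of the diene (three oxygen donors pushing toward C4) and the alkynoate (carbonyl pulling at the β-carbon), and chemoselectivity for the triple bond over the aryl ketone and the ester carbonyl, secured by the absence of any Lewis acid; the dilute acid of the work-up cleaves both silyl ethers and should leave the hindered aryl ester, the methyl ether and the benzyl ether.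

**Step 9**
Reactants: 17 3-acetyl-6-(benzyloxy)-2-hydroxy-4-pentylphenyl 4-hydroxy-2-methoxy-6-propylbenzoate
Product: 18 3-acetyl-2,6-dihydroxy-4-pentylphenyl 4-hydroxy-2-methoxy-6-propylbenzoate
Conditions: H2 (1 atm), Pd/C (10% palladium on carbon), EtOAc, rt
Reagents that add atoms: none
Why: Catalytic hydrogenolysis of the aryl benzyl ether under neutral conditions, which the hindered aryl ester, the methyl ether and the hydrogen-bonded aryl ketone should survive.

**Compound list**

1 | 5-bromo-1,2,3-trimethoxybenzene | COc1cc(Br)cc(OC)c1OC | starting material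
2 | pentylmagnesium bromide | CCCCC[Mg]Br | starting material
3 | 1,2,3-trimethoxy-5-pentylbenzene | CCCCCc1cc(OC)c(OC)c(OC)c1 | intermediate
4 | acetyl chloride | CC(Cl)=O | starting material
5 | 1-(2,3,4-trimethoxy-6-pentylphenyl)ethan-1-one | CCCCCc1cc(OC)c(OC)c(OC)c1C(C)=O | intermediate
6 | 1-(2,3,4-trihydroxy-6-pentylphenyl)ethan-1-one | CCCCCc1cc(O)c(O)c(O)c1C(C)=O | intermediate
7 | 1-[4-(benzyloxy)-2,3-dihydroxy-6-pentylphenyl]ethan-1-one | CCCCCc1cc(OCc2ccccc2)c(O)c(O)c1C(C)=O | intermediate
8 | hex-2-ynoic acid | CCCC#CC(=O)O | starting material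
9 | 3-acetyl-6-(benzyloxy)-2-hydroxy-4-pentylphenyl hex-2-ynoate | CCCCCc1cc(OCc2ccccc2)c(OC(=O)C#CCCC)c(O)c1C(C)=O | intermediate
10 | 1,1-dimethoxyethene | C=C(OC)OC | starting material
11 | 4,4-dimethoxybut-3-en-2-one | COC(OC)=CC(C)=O | intermediate
12 | lithium 4,4-dimethoxybuta-1,3-dien-2-olate | C=C([O-])C=C(OC)OC.[Li+] | intermediate
13 | 1,1-dimethoxy-3-(trimethylsilyloxy)buta-1,3-diene | COC(OC)=CC(=C)O[Si](C)(C)C | intermediate
14 | 3-acetyl-6-(benzyloxy)-4-pentyl-2-(trimethylsilyloxy)phenyl hex-2-ynoate | CCCCCc1cc(OCc2ccccc2)c(OC(=O)C#CCCC)c(O[Si](C)(C)C)c1C(C)=O | intermediate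
15 | 3-acetyl-6-(benzyloxy)-4-pentyl-2-(trimethylsilyloxy)phenyl 6,6-dimethoxy-2-propyl-4-(trimethylsilyloxy)cyclohexa-1,4-diene-1-carboxylate | CCCCCc1cc(OCc2ccccc2)c(OC(=O)C2=C(CCC)CC(O[Si](C)(C)C)=CC2(OC)OC)c(O[Si](C)(C)C)c1C(C)=O | intermediate
16 | 3-acetyl-6-(benzyloxy)-4-pentyl-2-(trimethylsilyloxy)phenyl 2-methoxy-6-propyl-4-(trimethylsilyloxy)benzoate | CCCCCc1cc(OCc2ccccc2)c(OC(=O)c2c(CCC)cc(O[Si](C)(C)C)cc2OC)c(O[Si](C)(C)C)c1C(C)=O | intermediate
17 | 3-acetyl-6-(benzyloxy)-2-hydroxy-4-pentylphenyl 4-hydroxy-2-methoxy-6-propylbenzoate | CCCCCc1cc(OCc2ccccc2)c(OC(=O)c2c(CCC)cc(O)cc2OC)c(O)c1C(C)=O | intermediate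
18 | 3-acetyl-2,6-dihydroxy-4-pentylphenyl 4-hydroxy-2-methoxy-6-propylbenzoate | CCCCCc1cc(O)c(OC(=O)c2c(CCC)cc(O)cc2OC)c(O)c1C(C)=O | target

**Step count**
Total: 9 steps (steps 1–5, 8 and 9 in the main line; steps 6 and 7 for the diene). Longest linear sequence: 7 steps (1, 2, 3, 4, 5, 8, 9).

**Steps most likely to fail**

Step 8. The cycloaddition at the β-substituted triple bond may be slow, the nucleophilic diene may instead take the acyl group from the activated aryl ester (loss of the ring A phenol), or traces of acid may destroy the diene. The fallback builds ring B first on a simple ester and then forms the hindered ester through an acylium-type mixed anhydride; it sets out from 13 and 7 and comes back to the route at 18. Commercial methyl hex-2-ynoate and 13 would be heated neat at 130 °C, where the cycloadduct methyl 6,6-dimethoxy-2-propyl-4-(trimethylsilyloxy)cyclohexa-1,4-diene-1-carboxylate F1 should form first and loss of methanol from F1 should give methyl 2-methoxy-6-propyl-4-(trimethylsilyloxy)benzoate F2 in the same flask. Dilute HCl would cleave the silyl ether of F2 to methyl 4-hydroxy-2-methoxy-6-propylbenzoate F3 and BnBr with K2CO3 in DMF would convert F3 into methyl 4-(benzyloxy)-2-methoxy-6-propylbenzoate F4 as the protected ester. KOH in DMSO/H2O at 100 °C would hydrolyse F4 to 4-(benzyloxy)-2-methoxy-6-propylbenzoic acid F5 as the free acid, and (CF3CO)2O in toluene would convert F5 into 4-(benzyloxy)-2-methoxy-6-propylbenzoic trifluoroacetic anhydride F6 which acylates through an acylium ion and so is not slowed by the two ortho substituents. With 7, F6 should acylate the non-chelated O-3 and give 3-acetyl-6-(benzyloxy)-2-hydroxy-4-pentylphenyl 4-(benzyloxy)-2-methoxy-6-propylbenzoate F7 as the bis(benzyl) ether of the target, and hydrogenolysis of both benzyl ethers of F7 (H2, Pd/C, EtOAc) would give 18.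

Step 5. Acylation may occur at the chelated oxygen or at both oxygens, or the neighbouring phenol or the pyridine catalyst may add to the alkynoate in a conjugate fashion. The fallback leaves only one hydroxyl free before the acylation; it sets out from 7 and comes back to the route at 18. MOMCl and iPr2NEt in CH2Cl2 would cap the non-chelated hydroxyl of 7 and give 1-[4-(benzyloxy)-2-hydroxy-3-(methoxymethoxy)-6-pentylphenyl]ethan-1-one F8 as the mono-acetal. BnBr and K2CO3 in DMF at 60 °C would benzylate the chelated hydroxyl of F8 to 1-[2,4-bis(benzyloxy)-3-(methoxymethoxy)-6-pentylphenyl]ethan-1-one F9 and HCl in MeOH would free O-3 of F9 to give 1-[2,4-bis(benzyloxy)-3-hydroxy-6-pentylphenyl]ethan-1-one F10 as the only phenol. Esterification of F10 with 8 as in step 5 would give 3-acetyl-2,6-bis(benzyloxy)-4-pentylphenyl hex-2-ynoate F11 which has no free hydroxyl and needs no silylation. Heating F11 with 13 in toluene at 110 °C should give the cycloadduct 3-acetyl-2,6-bis(benzyloxy)-4-pentylphenyl 6,6-dimethoxy-2-propyl-4-(trimethylsilyloxy)cyclohexa-1,4-diene-1-carboxylate F12 in the flask, and loss of methanol from F12 should give 3-acetyl-2,6-bis(benzyloxy)-4-pentylphenyl 2-methoxy-6-propyl-4-(trimethylsilyloxy)benzoate F13 as the arene. Dilute HCl would convert F13 into 3-acetyl-2,6-bis(benzyloxy)-4-pentylphenyl 4-hydroxy-2-methoxy-6-propylbenzoate F14 as the free phenol, and hydrogenolysis of both benzyl ethers of F14 (H2, Pd/C, EtOAc) would give 18.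

Step 6. The base may dehydrochlorinate acetyl chloride to ketene, or chloride may demethylate the dimethoxycarbenium intermediate so that it collapses to a β-keto ester. The fallback makes the same enone by addition–elimination at a dichlorovinyl ketone; it sets out from 4 and comes back to the route at 11. Acetyl chloride 4 and commercial 1,1-dichloroethene with AlCl3 in CH2Cl2 at 0 °C (Friedel–Crafts-type acylation of the alkene) would give 4,4,4-trichlorobutan-2-one F15 as the adduct. On distillation F15 would lose hydrogen chloride to give 4,4-dichlorobut-3-en-2-one F16 as a vinylogous acid chloride, and NaOMe (2 equiv) in MeOH at 0 °C would replace both vinylic chlorides of F16 by addition–elimination and give 11.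

**Further compounds**

F1 | step 8 | methyl 6,6-dimethoxy-2-propyl-4-(trimethylsilyloxy)cyclohexa-1,4-diene-1-carboxylate | CCCC1=C(C(=O)OC)C(OC)(OC)C=C(O[Si](C)(C)C)C1
F2 | step 8 | methyl 2-methoxy-6-propyl-4-(trimethylsilyloxy)benzoate | CCCc1cc(O[Si](C)(C)C)cc(OC)c1C(=O)OC
F3 | step 8 | methyl 4-hydroxy-2-methoxy-6-propylbenzoate | CCCc1cc(O)cc(OC)c1C(=O)OC
F4 | step 8 | methyl 4-(benzyloxy)-2-methoxy-6-propylbenzoate | CCCc1cc(OCc2ccccc2)cc(OC)c1C(=O)OC
F5 | step 8 | 4-(benzyloxy)-2-methoxy-6-propylbenzoic acid | CCCc1cc(OCc2ccccc2)cc(OC)c1C(=O)O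
F6 | step 8 | 4-(benzyloxy)-2-methoxy-6-propylbenzoic trifluoroacetic anhydride | CCCc1cc(OCc2ccccc2)cc(OC)c1C(=O)OC(=O)C(F)(F)F
F7 | step 8 | 3-acetyl-6-(benzyloxy)-2-hydroxy-4-pentylphenyl 4-(benzyloxy)-2-methoxy-6-propylbenzoate | CCCCCc1cc(OCc2ccccc2)c(OC(=O)c2c(CCC)cc(OCc3ccccc3)cc2OC)c(O)c1C(C)=O
F8 | step 5 | 1-[4-(benzyloxy)-2-hydroxy-3-(methoxymethoxy)-6-pentylphenyl]ethan-1-one | CCCCCc1cc(OCc2ccccc2)c(OCOC)c(O)c1C(C)=O
F9 | step 5 | 1-[2,4-bis(benzyloxy)-3-(methoxymethoxy)-6-pentylphenyl]ethan-1-one | CCCCCc1cc(OCc2ccccc2)c(OCOC)c(OCc2ccccc2)c1C(C)=O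
F10 | step 5 | 1-[2,4-bis(benzyloxy)-3-hydroxy-6-pentylphenyl]ethan-1-one | CCCCCc1cc(OCc2ccccc2)c(O)c(OCc2ccccc2)c1C(C)=O
F11 | step 5 | 3-acetyl-2,6-bis(benzyloxy)-4-pentylphenyl hex-2-ynoate | CCCCCc1cc(OCc2ccccc2)c(OC(=O)C#CCCC)c(OCc2ccccc2)c1C(C)=O
F12 | step 5 | 3-acetyl-2,6-bis(benzyloxy)-4-pentylphenyl 6,6-dimethoxy-2-propyl-4-(trimethylsilyloxy)cyclohexa-1,4-diene-1-carboxylate | CCCCCc1cc(OCc2ccccc2)c(OC(=O)C2=C(CCC)CC(O[Si](C)(C)C)=CC2(OC)OC)c(OCc2ccccc2)c1C(C)=O
F13 | step 5 | 3-acetyl-2,6-bis(benzyloxy)-4-pentylphenyl 2-methoxy-6-propyl-4-(trimethylsilyloxy)benzoate | CCCCCc1cc(OCc2ccccc2)c(OC(=O)c2c(CCC)cc(O[Si](C)(C)C)cc2OC)c(OCc2ccccc2)c1C(C)=O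
F14 | step 5 | 3-acetyl-2,6-bis(benzyloxy)-4-pentylphenyl 4-hydroxy-2-methoxy-6-propylbenzoate | CCCCCc1cc(OCc2ccccc2)c(OC(=O)c2c(CCC)cc(O)cc2OC)c(OCc2ccccc2)c1C(C)=O
F15 | step 6 | 4,4,4-trichlorobutan-2-one | CC(=O)CC(Cl)(Cl)Cl
F16 | step 6 | 4,4-dichlorobut-3-en-2-one | CC(=O)C=C(Cl)Cl
A1 | direct plan | 1-[4-(benzyloxy)-2,3-dihydroxy-6-pentylphenyl]ethan-1-one | CCCCCc1cc(OCc2ccccc2)c(O)c(O)c1C(C)=O
A2 | direct plan | 5-(benzyloxy)-2-iodo-1-methoxy-3-propylbenzene | CCCc1cc(OCc2ccccc2)cc(OC)c1I
A3 | direct plan | triisopropyl(3-methoxy-5-propylphenoxy)silane | CCCc1cc(O[Si](C(C)C)(C(C)C)C(C)C)cc(OC)c1
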